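Readings and results stem from a simulated flask from invented constants; scatter was added.

**Bench rule.** A millimole of E charged is counted at the bench as a millimole of D, which makes L the limiting reagent once E passes one equivalent. The gamma run breaks that rule: at an E/L ratio of 2.20 it still holds 31.7% of L at 90.0 s, while L and D together reach 98.6%. So in the gamma run Q, which E feeds into the reaction phase, leaves largely by Q → J, and Q + D → Z stays small.

- gamma: L 5 mM; E 11 mM; run made earlier
- flask: L 5.0 mM; E 7.50 mM; time 5.0 min; volume of the second phase over the first 0.25
gamma run (percent of the L charged)

| time / s | D / % | L / % |
|---|---|---|
| 25.0 | 38.1 | 62.1 |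
| 50.0 | 57.1 | 41.3 |
| 60.0 | 60.3 | 36.9 |
| 90.0 | 66.9 | 31.7 |

(scatter of a reading: 0.5 percentage points)
- D at 5.0 min, in percent of the L charged
- the change that raises the amount of D at 5.0 min, in percent of the L charged most ("none" if none brings more than 2 percentage points) (north-west / north / none)
- amount of D at 5.0 min, in percent of the L charged, after north
- in the second phase: E; everything else is in the first
- charges count per volume of the first phase; a concentration in a rate is the amount of a species over the volume of its own phase; every rate counts per litre of the first phase
- on the list of suspects stand: Q <-> E; L + Q -> D; Q + D -> Z; Q -> J
- the earlier runs hold the two phases in the same ratio of volumes as the flask asked about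

**Break-even level.** L + Q → D and Q → J are both first order in Q, so L takes the share L/(L + c) of Q. Far above c, each E consumed removes one L; far below c, each factor e in L costs c of E. Joining both ends gives: E consumed = (L° − L) + c·ln(L°/L), with L° the charge. Counting the gamma charge as consumed at its last reading gives a reading, high if E remained, of c = 6.60 mM, the break-even level of L, where both paths take equal shares, a selectivity factor in concentration form.

**Conversion price.** Converting half of L costs L°/2 + c·ln 2. In the asked flask that is 7.08 mM, and the charge of 7.50 mM exceeds it. The surplus buys L at the half-way share, so this reckoning gives 52.3% converted. The balance holds no transfer coefficient, so this reckoning favours north-west and leaves D in place after north.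

**The forecast.** It says 53.5%, north-west and 53.5% after north, using c near 6, and on north: “Doubling transfer only speeds an already finished run”.

**The result.** The asked flask gives 56.7%, north-west adding 24 percentage points, and 56.7% after north.

    Q ⇌ E, rate k1*([Q] - [E]/K1) per volume of the first phase (partition coefficient = 1.61, kL = 0.0354 s⁻¹)
    L + Q → D (k = 5.11 M⁻¹ s⁻¹)
    Q + D → Z (k = 0.258 M⁻¹ s⁻¹)
    Q → J (k = 0.0265 s⁻¹)

Q → J is the main reason the asked flask stops short: without that step D reaches 85.2%, against 56.7%. At 5.00 min L stands at 2.09 mM, below c, where the carried c gives L a share of 24.1%.

In the neighbour flask with 8.5 mM of L, the price is 8.83 mM, above the charge of E, so c places conversion near 43.9%. The computed neighbour flask holds 46.9% of D and 52% of L.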